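**Plan**

1. Locants used in all explanations: ring A = trihydroxycyclohexane ring (C1 CMe2, C3 CHOH, C5 C(OH)Me, C6 C(OH)); vinylene C7=C8; ring B = butenolide (C9 alpha, C10 beta, a12 gamma); chain a1–a12 runs from the alkyne carbon on ring C (the cyclohexenol ring, carbinol C3') to a12.
2. Retrosynthetic cuts, in order: the two O–Si bonds; C8–C9 (Stille); C6–C7 (alkenyl transfer to a C6 ketone); a5=a6 (Horner–Wadsworth–Emmons); C10–a12 plus O–a12 of ring B (tandem Sonogashira/lactonisation); ring C–a1 (Sonogashira).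
3. Forward: ketoisophorone gives one silyl-protected hydroxy-enone that feeds both carbocycles. Ring A is taken to a C5-hydroxy C6-ketone and joined at C6–C7; ring C is taken to a triflate and extended to a5; ring B is closed on a C6 enynol, extended to a6, joined at a5=a6, and finally joined at C8–C9.
4. Stereochemistry: C3 and C3' from one asymmetric transfer hydrogenation; C5 from epoxidation anti to the C3 silyloxy group; C6 from the C5 oxygen in the key step; alkene geometries from E-configured building blocks, E-selective olefinations, stereoretentive couplings and anti-oxymetalation (Z ylidene).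
5. Enabling feature: in ring A the tertiary C5–OH is cis to the C7=C8 vinyl group on the adjacent C6 carbinol (a trans-5,6-diol). A ring A C6 ketone whose O5 carries a metal can therefore receive an alkenyl ligand from that metal on exactly the required face, the face an untethered nucleophile is expected to avoid.

Key step: step 6

Remarks: compounds 1, 8, 15 and 19 are taken as commercial. Systematic names use their own numbering. The sense of induction in step 1 is assigned by analogy with aryl ketones (the alkene taking the place of the arene); the mirror-image catalyst would be used if the analogy fails. Polyene intermediates are handled under argon in the dark.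

Step 1
Reactants: 1 ketoisophorone (2,6,6-trimethylcyclohex-2-ene-1,4-dione)
Product: 2 (4S)-4-hydroxy-2,6,6-trimethylcyclohex-2-en-1-one
Conditions: RuCl(p-cymene)[(S,S)-TsDPEN] (cat.), HCO2H–Et3N, CH2Cl2, rt
Reagents that add atoms: none
Why: Noyori asymmetric transfer hydrogenation should reduce only the unhindered carbonyl (the other is flanked by the gem-dimethyl carbon and the methyl-bearing alkene carbon), and the chiral catalyst sets the C3/C3' carbinol as S.

Step 2
Reactants: 2 (4S)-4-hydroxy-2,6,6-trimethylcyclohex-2-en-1-one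
Product: 3 (4S)-4-[(tert-butyldimethylsilyl)oxy]-2,6,6-trimethylcyclohex-2-en-1-one
Conditions: TBSCl, imidazole, DMF, rt
Reagents that add atoms: tert-butyldimethylsilyl chloride, CC(C)(C)[Si](C)(C)Cl
Why: Standard silylation of a secondary alcohol; the bulky ether is the steric control element for step 3 and survives base, hydride and organometallic reagents.

Step 3
Reactants: 3 (4S)-4-[(tert-butyldimethylsilyl)oxy]-2,6,6-trimethylcyclohex-2-en-1-one
Product: 4 (1R,5S,6R)-5-[(tert-butyldimethylsilyl)oxy]-1,3,3-trimethyl-7-oxabicyclo[4.1.0]heptan-2-one (oxirane oxygen trans to the silyloxy group)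
Conditions: 30% aq. H2O2, NaOH (aq.), MeOH, 0 °C
Reagents that add atoms: hydrogen peroxide, OO
Why: Weitz–Scheffer nucleophilic epoxidation: hydroperoxide should add to C4 anti to the adjacent C3 silyloxy group and the enolate closes the oxirane, setting C4 and C5 with oxygen trans to OTBS.

Step 4
Reactants: 4 (1R,5S,6R)-5-[(tert-butyldimethylsilyl)oxy]-1,3,3-trimethyl-7-oxabicyclo[4.1.0]heptan-2-one
Product: 6 (2R,4S)-4-[(tert-butyldimethylsilyl)oxy]-2,6,6-trimethylcyclohexane-1,2-diol (either C1 carbinol epimer), via epoxy alcohol 5 (not isolated)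
Conditions: LiAlH4, THF, 0 °C to reflux; aq. NaOH work-up
Reagents that add atoms: none
Why: Hydride first reduces the ketone (5) and then opens the trisubstituted epoxide by SN2 attack at the secondary C4 (trans-diaxial opening with the silyloxy group equatorial), so the oxygen stays on C5 with its configuration; the new secondary carbinol is oxidised in step 5 and its configuration is irrelevant.

Step 5
Reactants: 6 (2R,4S)-4-[(tert-butyldimethylsilyl)oxy]-2,6,6-trimethylcyclohexane-1,2-diol
Product: 7 (2R,4S)-4-[(tert-butyldimethylsilyl)oxy]-2-hydroxy-2,6,6-trimethylcyclohexan-1-one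
Conditions: IBX, DMSO, 40 °C
Reagents that add atoms: none
Why: IBX oxidises the secondary alcohol of a secondary/tertiary 1,2-diol to the alpha-hydroxy ketone without glycol cleavage and leaves the tertiary C5 hydroxyl and the silyl ether untouched.

Step 6
Reactants: 7 (2R,4S)-4-[(tert-butyldimethylsilyl)oxy]-2-hydroxy-2,6,6-trimethylcyclohexan-1-one; 8 (E)-1,2-bis(tributylstannyl)ethene
Product: 12 (1R,2R,4S)-4-[(tert-butyldimethylsilyl)oxy]-2,6,6-trimethyl-1-[(E)-2-(tributylstannyl)ethenyl]cyclohexane-1,2-diol, via stannylvinyllithium 9 (not isolated), via aluminium alkoxide 10 (not isolated), via lithium aluminate 11 (not isolated)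
Conditions: 7, Me3Al (1.05 equiv), THF, −78 to 0 °C; separately 8, n-BuLi, THF, −78 °C; add 9 to 10 at −78 °C, then −78 to −20 °C; aq. KNaC4H4O6 work-up
Reagents that add atoms: none
Why: Proposed new method: protonolysis of one Al–Me bond by the tertiary C5 hydroxyl gives alkoxide 10, tin–lithium exchange on 8 gives 9, and their union gives the tetracoordinate alkoxy(alkenyl)dimethylaluminate 11, in which the aluminium anchored on the axial O5 sits over the face of the C6 carbonyl syn to O5 (the carbonyl being activated by the lithium counter-ion) and hands its sp2 ligand to C6 through a five-membered cyclic transition state (C5, O5, Al, C7, C6) with retention of the E geometry, the aluminium diolate being hydrolysed on work-up. The closest known reaction types are the Petasis borono-Mannich reaction (alkenyl transfer from a boron ate complex anchored on a neighbouring hydroxyl), alkoxide-directed delivery of unsaturated ligands from aluminium (hydroxyl-directed alkynylalane additions, syn-opening of glycal epoxides by alanes) and the addition of lithium alkenylalanates to ketones. No ring of the target is closed; the only ring is the temporary five-membered array of the transition state, and the aluminium tether leaves on hydrolysis. The new C6 stereocenter is controlled by the C5 stereocenter: delivery from O5 places the vinyl group cis to O5 and the C6 hydroxyl trans to it (6R). The step needs facial selectivity opposite to the intrinsic one (an untethered small nucleophile is expected to attack axially, anti to the axial C5–O bond), which the tether secures because the only carbon nucleophile present is bound to O5, and it needs alkenyl rather than methyl transfer, which the higher migratory aptitude of sp2 ligands in mixed alanates secures.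

Step 7
Reactants: 3 (4S)-4-[(tert-butyldimethylsilyl)oxy]-2,6,6-trimethylcyclohex-2-en-1-one
Product: 14 (4R)-4-[(tert-butyldimethylsilyl)oxy]-2,6,6-trimethylcyclohex-1-en-1-yl trifluoromethanesulfonate, via lithium enolate 13 (not isolated)
Conditions: LiBH(s-Bu)3, THF, −78 °C; then PhNTf2, −78 °C to rt
Reagents that add atoms: N-phenylbis(trifluoromethanesulfonimide), O=S(=O)(N(c1ccccc1)S(=O)(=O)C(F)(F)F)C(F)(F)F
Why: Conjugate hydride addition of the hindered borohydride (the carbonyl is too shielded for 1,2-attack and the beta-carbon carries no extra substituent) gives the regiodefined tetrasubstituted enolate 13, which is O-triflated; C3' is untouched and no new stereocenter remains in the product.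

Step 8
Reactants: 14 (4R)-4-[(tert-butyldimethylsilyl)oxy]-2,6,6-trimethylcyclohex-1-en-1-yl trifluoromethanesulfonate; 15 (2E)-3-methylpent-2-en-4-yn-1-ol
Product: 16 (2E)-5-{(4R)-4-[(tert-butyldimethylsilyl)oxy]-2,6,6-trimethylcyclohex-1-en-1-yl}-3-methylpent-2-en-4-yn-1-ol
Conditions: Pd(PPh3)4 (cat.), CuI (cat.), i-Pr2NH, DMF, 50 °C
Reagents that add atoms: none
Why: Sonogashira coupling of the alkenyl triflate with the terminal alkyne forms the ring C–a1 bond; the E a3=a4 geometry of 15 is carried over and the free alcohol is tolerated.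

Step 9
Reactants: 16 (2E)-5-{(4R)-4-[(tert-butyldimethylsilyl)oxy]-2,6,6-trimethylcyclohex-1-en-1-yl}-3-methylpent-2-en-4-yn-1-ol
Product: 17 (2E)-1-bromo-5-{(4R)-4-[(tert-butyldimethylsilyl)oxy]-2,6,6-trimethylcyclohex-1-en-1-yl}-3-methylpent-2-en-4-yne
Conditions: CBr4, PPh3, CH2Cl2, 0 °C
Reagents that add atoms: tetrabromomethane, BrC(Br)(Br)Br
Why: Appel reaction: SN2 displacement of the oxyphosphonium at the primary allylic carbon under neutral conditions keeps the alkene geometry and the silyl ether.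

Step 10
Reactants: 17 (2E)-1-bromo-5-{(4R)-4-[(tert-butyldimethylsilyl)oxy]-2,6,6-trimethylcyclohex-1-en-1-yl}-3-methylpent-2-en-4-yne
Product: 18 diethyl [(2E)-5-{(4R)-4-[(tert-butyldimethylsilyl)oxy]-2,6,6-trimethylcyclohex-1-en-1-yl}-3-methylpent-2-en-4-yn-1-yl]phosphonate
Conditions: P(OEt)3 (neat), 90 °C
Reagents that add atoms: triethyl phosphite, CCOP(OCC)OCC
Why: Michaelis–Arbuzov reaction of a primary allylic bromide, the standard entry to allylic phosphonates for polyene olefination.

Step 11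
Reactants: 19 propiolic acid
Product: 20 (2E)-2,3-dibromoprop-2-enoic acid
Conditions: Br2, CHCl3, 0 °C to rt
Reagents that add atoms: bromine, BrBr
Why: Anti addition of bromine across the triple bond gives the E dibromide, in which the carboxyl group is cis to the beta-bromine as the later lactonisation requires.

Step 12
Reactants: 20 (2E)-2,3-dibromoprop-2-enoic acid; 15 (2E)-3-methylpent-2-en-4-yn-1-ol
Product: 22 (5Z)-3-bromo-5-[(2E)-4-hydroxy-2-methylbut-2-en-1-ylidene]furan-2(5H)-one, via enynoic acid 21 (not isolated)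
Conditions: Pd(PPh3)4 (cat.), CuI (cat.), Et3N, MeCN, rt
Reagents that add atoms: none
Why: Sonogashira coupling occurs at the more reactive beta C–Br bond to give 21, whose carboxylate, cis to the alkyne, adds 5-exo-dig across the metal-activated triple bond (anti oxymetalation, then protodemetalation) to close ring B as the Z ylidene; the alpha C–Br bond is kept for step 16.

Step 13
Reactants: 22 (5Z)-3-bromo-5-[(2E)-4-hydroxy-2-methylbut-2-en-1-ylidene]furan-2(5H)-one
Product: 23 (2E)-4-[(2Z)-4-bromo-5-oxofuran-2(5H)-ylidene]-3-methylbut-2-enal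
Conditions: MnO2, CH2Cl2, rt
Reagents that add atoms: none
Why: Chemoselective MnO2 oxidation of an allylic alcohol to the enal under neutral conditions that the ylidene butenolide tolerates.

Step 14
Reactants: 23 (2E)-4-[(2Z)-4-bromo-5-oxofuran-2(5H)-ylidene]-3-methylbut-2-enal
Product: 24 (2E,4E)-6-[(2Z)-4-bromo-5-oxofuran-2(5H)-ylidene]-5-methylhexa-2,4-dienal
Conditions: Ph3P=CHCHO (slight excess), toluene, 60 °C
Reagents that add atoms: (triphenylphosphoranylidene)acetaldehyde, O=CC=P(c1ccccc1)(c1ccccc1)c1ccccc1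
Why: Wittig reaction with the stabilised formylmethylene ylide gives the E a7=a8 bond under base-free conditions; the more extended product aldehyde is less electrophilic, which should limit a second homologation.

Step 15
Reactants: 18 diethyl [(2E)-5-{(4R)-4-[(tert-butyldimethylsilyl)oxy]-2,6,6-trimethylcyclohex-1-en-1-yl}-3-methylpent-2-en-4-yn-1-yl]phosphonate; 24 (2E,4E)-6-[(2Z)-4-bromo-5-oxofuran-2(5H)-ylidene]-5-methylhexa-2,4-dienal
Product: 26 (5Z)-3-bromo-5-[(2E,4E,6E,8E)-11-{(4R)-4-[(tert-butyldimethylsilyl)oxy]-2,6,6-trimethylcyclohex-1-en-1-yl}-2,9-dimethylundeca-2,4,6,8-tetraen-10-yn-1-ylidene]furan-2(5H)-one, via phosphonate anion 25 (not isolated)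
Conditions: 18, KN(SiMe3)2, THF, −78 °C; then 24, −78 to −30 °C
Reagents that add atoms: none
Why: Horner–Wadsworth–Emmons olefination: the preformed allylic phosphonate anion 25 should add to the aldehyde faster than to the butenolide at low temperature, and elimination of phosphate gives the E a5=a6 bond (carbanion olefinations of ylidene-butenolide polyenals are precedented).

Step 16
Reactants: 12 (1R,2R,4S)-4-[(tert-butyldimethylsilyl)oxy]-2,6,6-trimethyl-1-[(E)-2-(tributylstannyl)ethenyl]cyclohexane-1,2-diol; 26 (5Z)-3-bromo-5-[(2E,4E,6E,8E)-11-{(4R)-4-[(tert-butyldimethylsilyl)oxy]-2,6,6-trimethylcyclohex-1-en-1-yl}-2,9-dimethylundeca-2,4,6,8-tetraen-10-yn-1-ylidene]furan-2(5H)-one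
Product: 27 bis(tert-butyldimethylsilyl) ether of the target at the C3 and C3' hydroxyls
Conditions: Pd2(dba)3·CHCl3 (cat.), AsPh3, NMP, 40 °C
Reagents that add atoms: none
Why: Stille coupling: oxidative addition into the butenolide C9–Br bond and transmetalation of the E alkenylstannane with retention form C8–C9; free tertiary hydroxyls are tolerated and couplings at the alpha-bromide of ylidene butenolides are precedented.

Step 17
Reactants: 27 bis(tert-butyldimethylsilyl) ether of the target
Product: 28 target, (5Z)-3-{(E)-2-[(1R,2R,4S)-1,2,4-trihydroxy-2,6,6-trimethylcyclohexyl]ethenyl}-5-[(2E,4E,6E,8E)-11-[(4R)-4-hydroxy-2,6,6-trimethylcyclohex-1-en-1-yl]-2,9-dimethylundeca-2,4,6,8-tetraen-10-yn-1-ylidene]furan-2(5H)-one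
Conditions: HF·pyridine, pyridine, THF, 0 °C to rt
Reagents that add atoms: none
Why: Buffered fluoride cleavage of the two secondary silyl ethers, chosen over basic fluoride sources because the ylidene butenolide is base-sensitive; no stereocenter is touched.

**Compound list**

1 | ketoisophorone (2,6,6-trimethylcyclohex-2-ene-1,4-dione) | CC1=CC(=O)CC(C)(C)C1=O | starting material
2 | (4S)-4-hydroxy-2,6,6-trimethylcyclohex-2-en-1-one | O=C1C(C)(C)C[C@H](O)C=C1C | intermediate
3 | (4S)-4-[(tert-butyldimethylsilyl)oxy]-2,6,6-trimethylcyclohex-2-en-1-one | O=C1C(C)(C)C[C@H](O[Si](C)(C)C(C)(C)C)C=C1C | intermediate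
4 | (1R,5S,6R)-5-[(tert-butyldimethylsilyl)oxy]-1,3,3-trimethyl-7-oxabicyclo[4.1.0]heptan-2-one | O=C1C(C)(C)C[C@H](O[Si](C)(C)C(C)(C)C)[C@H]2O[C@@]12C | intermediate
5 | 5-[(tert-butyldimethylsilyl)oxy]-1,3,3-trimethyl-7-oxabicyclo[4.1.0]heptan-2-ol (ring configurations as in 4, carbinol epimers, present as its aluminate) | OC1C(C)(C)C[C@H](O[Si](C)(C)C(C)(C)C)[C@H]2O[C@@]12C | intermediate
6 | (2R,4S)-4-[(tert-butyldimethylsilyl)oxy]-2,6,6-trimethylcyclohexane-1,2-diol (C1 epimers) | OC1C(C)(C)C[C@H](O[Si](C)(C)C(C)(C)C)C[C@@]1(C)O | intermediate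
7 | (2R,4S)-4-[(tert-butyldimethylsilyl)oxy]-2-hydroxy-2,6,6-trimethylcyclohexan-1-one | O=C1C(C)(C)C[C@H](O[Si](C)(C)C(C)(C)C)C[C@@]1(C)O | intermediate
8 | (E)-1,2-bis(tributylstannyl)ethene | CCCC[Sn](CCCC)(CCCC)/C=C/[Sn](CCCC)(CCCC)CCCC | starting material
9 | (E)-2-(tributylstannyl)ethenyllithium | [Li]/C=C/[Sn](CCCC)(CCCC)CCCC | intermediate
10 | dimethylaluminium alkoxide of 7 (Al on the tertiary oxygen) | O=C1C(C)(C)C[C@H](O[Si](C)(C)C(C)(C)C)C[C@@]1(C)O[Al](C)C | intermediate
11 | lithium alkoxy(dimethyl)[(E)-2-(tributylstannyl)ethenyl]aluminate derived from 10 and 9 | [Li+].O=C1C(C)(C)C[C@H](O[Si](C)(C)C(C)(C)C)C[C@@]1(C)O[Al-](C)(C)/C=C/[Sn](CCCC)(CCCC)CCCC | intermediate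
12 | (1R,2R,4S)-4-[(tert-butyldimethylsilyl)oxy]-2,6,6-trimethyl-1-[(E)-2-(tributylstannyl)ethenyl]cyclohexane-1,2-diol | CCCC[Sn](CCCC)(CCCC)/C=C/[C@@]1(O)C(C)(C)C[C@H](O[Si](C)(C)C(C)(C)C)C[C@@]1(C)O | intermediate
13 | lithium (4R)-4-[(tert-butyldimethylsilyl)oxy]-2,6,6-trimethylcyclohex-1-en-1-olate | CC1=C(O[Li])C(C)(C)C[C@H](O[Si](C)(C)C(C)(C)C)C1 | intermediate
14 | (4R)-4-[(tert-butyldimethylsilyl)oxy]-2,6,6-trimethylcyclohex-1-en-1-yl trifluoromethanesulfonate | CC1=C(OS(=O)(=O)C(F)(F)F)C(C)(C)C[C@H](O[Si](C)(C)C(C)(C)C)C1 | intermediate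
15 | (2E)-3-methylpent-2-en-4-yn-1-ol | C#C/C(C)=C/CO | starting material
16 | (2E)-5-{(4R)-4-[(tert-butyldimethylsilyl)oxy]-2,6,6-trimethylcyclohex-1-en-1-yl}-3-methylpent-2-en-4-yn-1-ol | CC1=C(C#C/C(C)=C/CO)C(C)(C)C[C@H](O[Si](C)(C)C(C)(C)C)C1 | intermediate
17 | (2E)-1-bromo-5-{(4R)-4-[(tert-butyldimethylsilyl)oxy]-2,6,6-trimethylcyclohex-1-en-1-yl}-3-methylpent-2-en-4-yne | CC1=C(C#C/C(C)=C/CBr)C(C)(C)C[C@H](O[Si](C)(C)C(C)(C)C)C1 | intermediate
18 | diethyl [(2E)-5-{(4R)-4-[(tert-butyldimethylsilyl)oxy]-2,6,6-trimethylcyclohex-1-en-1-yl}-3-methylpent-2-en-4-yn-1-yl]phosphonate | CC1=C(C#C/C(C)=C/CP(=O)(OCC)OCC)C(C)(C)C[C@H](O[Si](C)(C)C(C)(C)C)C1 | intermediate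
19 | propiolic acid | C#CC(=O)O | starting material
20 | (2E)-2,3-dibromoprop-2-enoic acid | OC(=O)/C(Br)=C\Br | intermediate
21 | (2E,6E)-2-bromo-8-hydroxy-6-methylocta-2,6-dien-4-ynoic acid (carboxyl cis to the alkyne) | OC(=O)/C(Br)=C\C#C/C(C)=C/CO | intermediate
22 | (5Z)-3-bromo-5-[(2E)-4-hydroxy-2-methylbut-2-en-1-ylidene]furan-2(5H)-one | OC/C=C(C)/C=C1C=C(Br)C(=O)O/1 | intermediate
23 | (2E)-4-[(2Z)-4-bromo-5-oxofuran-2(5H)-ylidene]-3-methylbut-2-enal | O=C/C=C(C)/C=C1C=C(Br)C(=O)O/1 | intermediate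
24 | (2E,4E)-6-[(2Z)-4-bromo-5-oxofuran-2(5H)-ylidene]-5-methylhexa-2,4-dienal | O=C/C=C/C=C(C)/C=C1C=C(Br)C(=O)O/1 | intermediate
25 | potassium salt of the alpha-carbanion of phosphonate 18 | [K+].CC1=C(C#C/C(C)=C/[CH-]P(=O)(OCC)OCC)C(C)(C)C[C@H](O[Si](C)(C)C(C)(C)C)C1 | intermediate
26 | (5Z)-3-bromo-5-[(2E,4E,6E,8E)-11-{(4R)-4-[(tert-butyldimethylsilyl)oxy]-2,6,6-trimethylcyclohex-1-en-1-yl}-2,9-dimethylundeca-2,4,6,8-tetraen-10-yn-1-ylidene]furan-2(5H)-one | CC1=C(C#C/C(C)=C/C=C/C=C/C=C(C)/C=C2C=C(Br)C(=O)O/2)C(C)(C)C[C@H](O[Si](C)(C)C(C)(C)C)C1 | intermediate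
27 | bis(tert-butyldimethylsilyl) ether of the target (silyl groups on the C3 and C3' oxygens) | CC1=C(C#C/C(C)=C/C=C/C=C/C=C(C)/C=C2C=C(/C=C/[C@@]3(O)C(C)(C)C[C@H](O[Si](C)(C)C(C)(C)C)C[C@@]3(C)O)C(=O)O/2)C(C)(C)C[C@H](O[Si](C)(C)C(C)(C)C)C1 | intermediate
28 | (5Z)-3-{(E)-2-[(1R,2R,4S)-1,2,4-trihydroxy-2,6,6-trimethylcyclohexyl]ethenyl}-5-[(2E,4E,6E,8E)-11-[(4R)-4-hydroxy-2,6,6-trimethylcyclohex-1-en-1-yl]-2,9-dimethylundeca-2,4,6,8-tetraen-10-yn-1-ylidene]furan-2(5H)-one | CC1=C(C#C/C(C)=C/C=C/C=C/C=C(C)/C=C2C=C(/C=C/[C@@]3(O)C(C)(C)C[C@H](O)C[C@@]3(C)O)C(=O)O/2)C(C)(C)C[C@H](O)C1 | target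

**Summary**

Total step count: 17. Longest linear sequence: 9 steps (steps 1, 2, 7, 8, 9, 10, 15, 16, 17).

Steps most likely to fail:

1. Step 6 (proposed method). The alkenyl ligand may transfer too slowly or methyl may transfer instead, reagent that escapes the tether may attack the opposite face, or the aluminium alkoxide may trigger an alpha-ketol rearrangement. The fallback uses known chemistry, sets out from 7 and comes back at 12. Ketol 7 is converted into its bromomagnesium alkoxide and treated with ethynylmagnesium bromide (HC≡CMgBr, THF, 0 °C), a chelation-directed acetylide addition to an alpha-hydroxy ketone; the C1 epimers are separated by chromatography to give (1S,2R,4S)-4-[(tert-butyldimethylsilyl)oxy]-1-ethynyl-2,6,6-trimethylcyclohexane-1,2-diol F1. Palladium-catalysed syn-hydrostannation of the terminal alkyne (Bu3SnH, PdCl2(PPh3)2 cat., THF), which places tin on the terminal carbon of a hindered tertiary propargylic alcohol, then gives 12.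

2. Step 15. The carbanion or the amide base may attack the bromobutenolide (conjugate addition, ring opening), or E selectivity at a5=a6 may be incomplete. The fallback builds the polyene before the butenolide; it sets out from 15 and 18 and comes back at 26. Enynol 15 is C-silylated through its dianion (EtMgBr 2 equiv, Me3SiCl 1 equiv, THF) to (2E)-3-methyl-5-(trimethylsilyl)pent-2-en-4-yn-1-ol F2, oxidised (MnO2, CH2Cl2) to (2E)-3-methyl-5-(trimethylsilyl)pent-2-en-4-ynal F3, and homologated (Ph3P=CHCHO, toluene, 60 °C) to (2E,4E)-5-methyl-7-(trimethylsilyl)hepta-2,4-dien-6-ynal F4. Olefination of F4 with anion 25 (from 18 and KN(SiMe3)2, THF, −78 °C) gives tert-butyl{[(1R)-4-[(3E,5E,7E,9E)-3,10-dimethyl-12-(trimethylsilyl)dodeca-3,5,7,9-tetraene-1,11-diyn-1-yl]-3,5,5-trimethylcyclohex-3-en-1-yl]oxy}dimethylsilane F5. Methanolysis (K2CO3, MeOH) gives the terminal alkyne tert-butyl{[(1R)-4-[(3E,5E,7E,9E)-3,10-dimethyldodeca-3,5,7,9-tetraene-1,11-diyn-1-yl]-3,5,5-trimethylcyclohex-3-en-1-yl]oxy}dimethylsilane F6. Tandem Sonogashira coupling/lactonisation of F6 with 20 (Pd(PPh3)4 cat., CuI cat., Et3N, MeCN) proceeds through (2E,6E,8E,10E,12E)-2-bromo-15-{(4R)-4-[(tert-butyldimethylsilyl)oxy]-2,6,6-trimethylcyclohex-1-en-1-yl}-6,13-dimethylpentadeca-2,6,8,10,12-pentaene-4,14-diynoic acid F7 and gives 26, so the butenolide never meets a strong base.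

3. Step 17. Acid or fluoride may isomerise or degrade the polyene butenolide, or ionise the tertiary allylic C6 alcohol, at the last stage. The fallback removes the silyl groups before the last carbon–carbon bond is made; it sets out from 12 and 26 and comes back at 28. Stannane 12 is desilylated (Bu4NF, THF) to (1R,2R,4S)-2,6,6-trimethyl-1-[(E)-2-(tributylstannyl)ethenyl]cyclohexane-1,2,4-triol F8. Bromide 26 is desilylated (Bu4NF, AcOH, THF) to (5Z)-3-bromo-5-[(2E,4E,6E,8E)-11-[(4R)-4-hydroxy-2,6,6-trimethylcyclohex-1-en-1-yl]-2,9-dimethylundeca-2,4,6,8-tetraen-10-yn-1-ylidene]furan-2(5H)-one F9. Stille coupling of F8 with F9 (Pd2(dba)3·CHCl3 cat., AsPh3, NMP, 40 °C) then gives 28 directly.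

Further compounds
F1 | step 6 | (1S,2R,4S)-4-[(tert-butyldimethylsilyl)oxy]-1-ethynyl-2,6,6-trimethylcyclohexane-1,2-diol | C#C[C@@]1(O)C(C)(C)C[C@H](O[Si](C)(C)C(C)(C)C)C[C@@]1(C)O
F2 | step 15 | (2E)-3-methyl-5-(trimethylsilyl)pent-2-en-4-yn-1-ol | C[Si](C)(C)C#C/C(C)=C/CO
F3 | step 15 | (2E)-3-methyl-5-(trimethylsilyl)pent-2-en-4-ynal | C[Si](C)(C)C#C/C(C)=C/C=O
F4 | step 15 | (2E,4E)-5-methyl-7-(trimethylsilyl)hepta-2,4-dien-6-ynal | C[Si](C)(C)C#C/C(C)=C/C=C/C=O
F5 | step 15 | tert-butyl{[(1R)-4-[(3E,5E,7E,9E)-3,10-dimethyl-12-(trimethylsilyl)dodeca-3,5,7,9-tetraene-1,11-diyn-1-yl]-3,5,5-trimethylcyclohex-3-en-1-yl]oxy}dimethylsilane | CC1=C(C#C/C(C)=C/C=C/C=C/C=C(C)/C#C[Si](C)(C)C)C(C)(C)C[C@H](O[Si](C)(C)C(C)(C)C)C1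
F6 | step 15 | tert-butyl{[(1R)-4-[(3E,5E,7E,9E)-3,10-dimethyldodeca-3,5,7,9-tetraene-1,11-diyn-1-yl]-3,5,5-trimethylcyclohex-3-en-1-yl]oxy}dimethylsilane | CC1=C(C#C/C(C)=C/C=C/C=C/C=C(C)/C#C)C(C)(C)C[C@H](O[Si](C)(C)C(C)(C)C)C1
F7 | step 15 | (2E,6E,8E,10E,12E)-2-bromo-15-{(4R)-4-[(tert-butyldimethylsilyl)oxy]-2,6,6-trimethylcyclohex-1-en-1-yl}-6,13-dimethylpentadeca-2,6,8,10,12-pentaene-4,14-diynoic acid | CC1=C(C#C/C(C)=C/C=C/C=C/C=C(C)/C#C/C=C(Br)\C(O)=O)C(C)(C)C[C@H](O[Si](C)(C)C(C)(C)C)C1
F8 | step 17 | (1R,2R,4S)-2,6,6-trimethyl-1-[(E)-2-(tributylstannyl)ethenyl]cyclohexane-1,2,4-triol | CCCC[Sn](CCCC)(CCCC)/C=C/[C@@]1(O)C(C)(C)C[C@H](O)C[C@@]1(C)O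
F9 | step 17 | (5Z)-3-bromo-5-[(2E,4E,6E,8E)-11-[(4R)-4-hydroxy-2,6,6-trimethylcyclohex-1-en-1-yl]-2,9-dimethylundeca-2,4,6,8-tetraen-10-yn-1-ylidene]furan-2(5H)-one | CC1=C(C#C/C(C)=C/C=C/C=C/C=C(C)/C=C2C=C(Br)C(=O)O/2)C(C)(C)C[C@H](O)C1
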